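**Retrosynthetic overview**
1. Locants: guaiacyl unit C1–C9 (arene = ring A), central syringyl unit C1'–C9' (arene = ring D), glycerol unit C1''–C9'' (arene = ring E); ring B = O1/C7/C8/C8'/C9', ring C = O/C9/C8/C8'/C7'. The core is cis-fused with ring A exo at C7 and ring D endo at C7'; the side chain is threo (7''R,8''R).
2. End game: debenzylation and desilylation; before that, C7' is completed by two disconnections: C7'–H (hydride to the bicyclic oxocarbenium ion from the convex face) and C7'–C1' (aryllithium 23 plus lactone 11).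
3. Key step: ring B is closed by the O1–C7 bond in an acid-triggered ring expansion of cyclopropane-fused lactone 9 (3-oxabicyclo[3.1.0]hexanone to 3,7-dioxabicyclo[3.3.0]octanone). It is made possible by the para oxygen on C4 of ring A, which is conjugated through ring A to C7 and faces the lactone carbonyl C7' on C8' across the push–pull cyclopropane bond C7–C8', with the C9' hydroxymethyl group on C8' placed to capture C7.
4. Cyclopropane 4 comes from O-benzylconiferaldehyde and diethyl bromomalonate by an organocatalytic Michael/alkylation that sets C8; C7, C8' and C7' are relayed from C8. Aryl bromide 22 (rings D and E, C7''/C8'') comes from an Evans syn glycolate aldol.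
5. Order of ring formation: cyclopropane, then the lactone form of ring C, then ring B (key step); ring C reaches its final oxidation level at C7' last.

Key step: step 6

Remark: compounds 1, 3, 12, 13, 15 and 18 are taken as commercial; ArD = 3,5-dimethoxy-4-{[(1R,2R)-1-(4-benzyloxy-3,5-dimethoxyphenyl)-1,3-bis(tert-butyldimethylsilyloxy)propan-2-yl]oxy}phenyl.

**Route**

Step 1
Reactants: 1 (E)-coniferaldehyde
Product: 2 (E)-3-(4-benzyloxy-3-methoxyphenyl)prop-2-enal
Conditions: BnBr, K2CO3, DMF, rt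
Reagents that add atoms: benzyl bromide, BrCc1ccccc1
Why: Williamson etherification of the phenol; the benzyl ether lasts until the final hydrogenolysis and keeps the C4 oxygen of ring A as a donor for the key step.

Step 2
Reactants: 2 (E)-3-(4-benzyloxy-3-methoxyphenyl)prop-2-enal; 3 diethyl 2-bromomalonate
Product: 4 diethyl (2S,3R)-2-formyl-3-(4-benzyloxy-3-methoxyphenyl)cyclopropane-1,1-dicarboxylate
Conditions: (R)-α,α-diphenylprolinol trimethylsilyl ether (20 mol %), 2,6-lutidine, CH2Cl2, 0 °C → rt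
Reagents that add atoms: none
Why: Organocatalytic Michael-initiated ring closure (iminium then enamine activation), in which the diphenyl(silyloxy)methyl group of the (R)-catalyst shields one face of the E-iminium ion so that the bromomalonate adds to the open face of C7 and a 3-exo-tet alkylation closes the trans cyclopropane, fixing C8 in the configuration that becomes 8S.

Step 3
Reactants: 4 diethyl (2S,3R)-2-formyl-3-(4-benzyloxy-3-methoxyphenyl)cyclopropane-1,1-dicarboxylate
Product: 6 ethyl (1R,5S,6R)-6-(4-benzyloxy-3-methoxyphenyl)-2-oxo-3-oxabicyclo[3.1.0]hexane-1-carboxylate, via hydroxymethyl diester 5 (not isolated)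
Conditions: NaBH4, EtOH, 0 °C → rt; aq. NH4Cl
Reagents that add atoms: none
Why: Chemoselective borohydride reduction of the aldehyde followed by lactonisation of the C9 hydroxyl onto the only ester within reach (the cis one), which differentiates the two ester groups on C8'.

Step 4
Reactants: 6 ethyl (1R,5S,6R)-6-(4-benzyloxy-3-methoxyphenyl)-2-oxo-3-oxabicyclo[3.1.0]hexane-1-carboxylate
Product: 8 (1R,5S,6R)-6-(4-benzyloxy-3-methoxyphenyl)-2-oxo-3-oxabicyclo[3.1.0]hexane-1-carboxylic acid, via hydroxy diacid 7 (not isolated)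
Conditions: LiOH·H2O, THF/H2O, 0 °C → rt; then 1 M HCl to pH 2, 0 °C
Reagents that add atoms: lithium hydroxide, [Li+].[OH-]
Why: Saponification cleaves the ethyl ester (and, reversibly, the lactone), and on acidification the cis γ-hydroxy acid of 7 relactonises, so that only the carboxyl group cis to ring A stays free.

Step 5
Reactants: 8 (1R,5S,6R)-6-(4-benzyloxy-3-methoxyphenyl)-2-oxo-3-oxabicyclo[3.1.0]hexane-1-carboxylic acid
Product: 9 (1R,5S,6R)-6-(4-benzyloxy-3-methoxyphenyl)-1-(hydroxymethyl)-3-oxabicyclo[3.1.0]hexan-2-one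
Conditions: BH3·SMe2, THF, 0 °C → rt; MeOH quench
Reagents that add atoms: none
Why: Chemoselective borane reduction, since a free carboxylic acid is reduced much faster than a lactone, gives the C9' hydroxymethyl group geminal to the lactone carbonyl.

Step 6
Reactants: 9 (1R,5S,6R)-6-(4-benzyloxy-3-methoxyphenyl)-1-(hydroxymethyl)-3-oxabicyclo[3.1.0]hexan-2-one
Product: 11 (1S,5S,6R)-6-(4-benzyloxy-3-methoxyphenyl)-3,7-dioxabicyclo[3.3.0]octan-2-one, via ring-opened zwitterion 10 (not isolated)
Conditions: Sc(OTf)3 (10 mol %), (CF3)2CHOH/CH2Cl2 1:4, 0.02 M, 0 °C → rt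
Reagents that add atoms: none
Why: Proposed new method: Sc(OTf)3 activates the lactone carbonyl C7'=O while the para oxygen on C4 of ring A pushes, so the push–pull cyclopropane bond C7–C8' breaks heterolytically to zwitterion 10 (quinoid benzylic cation at C7, an O-benzylated para-quinone methide, plus a scandium-bound lactone enolate at C8'); the C9' hydroxyl then adds to C7 and the enolate is protonated, a strain-driven isomerisation of the 3-oxabicyclo[3.1.0]hexanone into the 3,7-dioxabicyclo[3.3.0]octanone. The closest known reaction types are the acid-catalysed ring opening of donor–acceptor cyclopropanes by alcohols in fluorinated alcohol media, the Cloke–Wilson rearrangement of acyl cyclopropanes and the intramolecular oxa-1,6-addition to para-quinone methides; new here is a hydroxymethyl nucleophile sitting on the acceptor carbon of a singly activated lactone cyclopropane. Ring B closes by the O1–C7 bond in a 5-exo-trig attack on the exocyclic C7=C1 bond of the quinoid cation. C8 is not touched and relays its configuration: C8' is set on enolate protonation because only the cis-fused bicycle can form and the centre is epimerisable towards it, and C7 is set with ring A exo (trans to C9), which is the less crowded approach and, as ionisation at C7 is reversible, also the thermodynamic outcome. The step needs capture of C7 by the C9' hydroxyl to outrun loss of H8 and intermolecular arene capture; the geminal placement of the nucleophile, high dilution, low temperature and the non-nucleophilic ionising medium secure this.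

Step 7
Reactants: 12 4-bromo-2,6-dimethoxyphenol; 13 bromoacetic acid
Product: 14 2-(4-bromo-2,6-dimethoxyphenoxy)acetic acid
Conditions: NaOH, H2O, 100 °C; then HCl
Reagents that add atoms: none
Why: Williamson ether synthesis of an aryloxyacetic acid; the phenoxide displaces bromide from the carboxylate salt of 13.

Step 8
Reactants: 14 2-(4-bromo-2,6-dimethoxyphenoxy)acetic acid; 15 (S)-4-benzyloxazolidin-2-one
Product: 17 (S)-4-benzyl-3-[2-(4-bromo-2,6-dimethoxyphenoxy)acetyl]oxazolidin-2-one, via mixed pivalic anhydride 16 (not isolated)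
Conditions: PivCl, Et3N, THF, −20 °C; then 15, LiCl, −20 °C → rt
Reagents that add atoms: none
Why: N-Acylation of the oxazolidinone through the mixed anhydride, which is attacked at the less hindered aryloxyacetyl carbonyl.

Step 9
Reactants: 17 (S)-4-benzyl-3-[2-(4-bromo-2,6-dimethoxyphenoxy)acetyl]oxazolidin-2-one; 18 4-benzyloxy-3,5-dimethoxybenzaldehyde
Product: 20 (S)-4-benzyl-3-[(2S,3R)-3-(4-benzyloxy-3,5-dimethoxyphenyl)-2-(4-bromo-2,6-dimethoxyphenoxy)-3-hydroxypropanoyl]oxazolidin-2-one, via Z-boron enolate 19 (not isolated)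
Conditions: Bu2BOTf, iPr2NEt, CH2Cl2, −78 → 0 °C; then 18, −78 → 0 °C; H2O2, MeOH, pH 7 buffer
Reagents that add atoms: none
Why: Evans syn glycolate aldol reaction, in which the Z-dibutylboron enolate reacts through a closed chair transition state on the face away from the benzyl group of the auxiliary and sets C8'' and C7'' together as the syn (threo) pair.

Step 10
Reactants: 20 (S)-4-benzyl-3-[(2S,3R)-3-(4-benzyloxy-3,5-dimethoxyphenyl)-2-(4-bromo-2,6-dimethoxyphenoxy)-3-hydroxypropanoyl]oxazolidin-2-one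
Product: 21 (1R,2R)-1-(4-benzyloxy-3,5-dimethoxyphenyl)-2-(4-bromo-2,6-dimethoxyphenoxy)propane-1,3-diol
Conditions: LiBH4, THF, H2O (1 equiv), 0 °C
Reagents that add atoms: none
Why: Reductive cleavage of the N-acyl oxazolidinone gives the primary alcohol C9'' without touching either stereocentre or the aryl bromide and returns the auxiliary.

Step 11
Reactants: 21 (1R,2R)-1-(4-benzyloxy-3,5-dimethoxyphenyl)-2-(4-bromo-2,6-dimethoxyphenoxy)propane-1,3-diol
Product: 22 (1R,2R)-1-(4-benzyloxy-3,5-dimethoxyphenyl)-2-(4-bromo-2,6-dimethoxyphenoxy)-1,3-bis(tert-butyldimethylsilyloxy)propane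
Conditions: TBSOTf, 2,6-lutidine, CH2Cl2, 0 °C
Reagents that add atoms: tert-butyldimethylsilyl triflate, CC(C)(C)[Si](C)(C)OS(=O)(=O)C(F)(F)F
Why: Silylation of both hydroxyl groups, with the silyl triflate needed for the hindered benzylic one, gives ethers that tolerate the aryllithium and are removed by fluoride without acid.

Step 12
Reactants: 22 (1R,2R)-1-(4-benzyloxy-3,5-dimethoxyphenyl)-2-(4-bromo-2,6-dimethoxyphenoxy)-1,3-bis(tert-butyldimethylsilyloxy)propane; 11 (1S,5S,6R)-6-(4-benzyloxy-3-methoxyphenyl)-3,7-dioxabicyclo[3.3.0]octan-2-one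
Product: 24 (1S,5S,6R)-2-ArD-6-(4-benzyloxy-3-methoxyphenyl)-3,7-dioxabicyclo[3.3.0]octan-2-ol (lactol at C7'; anomeric mixture), via aryllithium 23 (not isolated)
Conditions: n-BuLi, THF, −78 °C; then 11, −78 °C; aq. NH4Cl
Reagents that add atoms: none
Why: Bromine–lithium exchange and 1,2-addition of the aryllithium to the lactone carbonyl C7', where the lithium salt of 24 persists at −78 °C and so prevents a second addition.

Step 13
Reactants: 24 (1S,5S,6R)-2-ArD-6-(4-benzyloxy-3-methoxyphenyl)-3,7-dioxabicyclo[3.3.0]octan-2-ol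
Product: 26 (1S,2S,5S,6R)-2-ArD-6-(4-benzyloxy-3-methoxyphenyl)-3,7-dioxabicyclo[3.3.0]octane (ArD endo; ring A exo), via oxocarbenium ion 25 (not isolated)
Conditions: Et3SiH, BF3·OEt2, CH2Cl2, −78 → −40 °C; Et3N then aq. NaHCO3
Reagents that add atoms: none
Why: Ionic hydrogenation of the lactol, in which BF3 ionises the hemiketal to the aryl-stabilised bicyclic oxocarbenium ion 25 and the silane delivers hydride to C7' from the convex face of the cis-fused bicycle, so that ring D ends on the concave face (endo, cis to C9'), the kinetic 7'S configuration.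

Step 14
Reactants: 26 (1S,2S,5S,6R)-2-ArD-6-(4-benzyloxy-3-methoxyphenyl)-3,7-dioxabicyclo[3.3.0]octane
Product: 27 4,4''-di-O-benzyl ether of the target (7''- and 9''-hydroxyl groups free)
Conditions: Bu4NF, AcOH, THF, 0 °C → rt
Reagents that add atoms: none
Why: Buffered fluoride cleaves both silyl ethers under non-acidic conditions, which leaves the acid-labile endo aryl centre C7' untouched.

Step 15
Reactants: 27 4,4''-di-O-benzyl ether of the target
Product: 28 target CNP0317965.1 (7R,8S,7'S,8'S,7''R,8''R)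
Conditions: H2 (1 atm), 10% Pd/C, EtOAc/EtOH, rt
Reagents that add atoms: none
Why: Neutral hydrogenolysis of the two aryl benzyl ethers, which are cleaved faster than the benzylic C–O bonds of rings B and C and of C7'', frees both phenols.

**Compound list**
1 | (E)-coniferaldehyde | COc1cc(/C=C/C=O)ccc1O | starting material
2 | (E)-3-(4-benzyloxy-3-methoxyphenyl)prop-2-enal | COc1cc(/C=C/C=O)ccc1OCc1ccccc1 | intermediate
3 | diethyl 2-bromomalonate | CCOC(=O)C(Br)C(=O)OCC | starting material
4 | diethyl (2S,3R)-2-formyl-3-(4-benzyloxy-3-methoxyphenyl)cyclopropane-1,1-dicarboxylate | O=C[C@H]1[C@H](c2ccc(OCc3ccccc3)c(OC)c2)C1(C(=O)OCC)C(=O)OCC | intermediate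
5 | diethyl (2S,3R)-2-(hydroxymethyl)-3-(4-benzyloxy-3-methoxyphenyl)cyclopropane-1,1-dicarboxylate (not isolated) | OC[C@H]1[C@H](c2ccc(OCc3ccccc3)c(OC)c2)C1(C(=O)OCC)C(=O)OCC | intermediate
6 | ethyl (1R,5S,6R)-6-(4-benzyloxy-3-methoxyphenyl)-2-oxo-3-oxabicyclo[3.1.0]hexane-1-carboxylate | CCOC(=O)[C@]12C(=O)OC[C@H]1[C@@H]2c1ccc(OCc2ccccc2)c(OC)c1 | intermediate
7 | (2S,3R)-2-(hydroxymethyl)-3-(4-benzyloxy-3-methoxyphenyl)cyclopropane-1,1-dicarboxylic acid (not isolated) | OC[C@H]1[C@H](c2ccc(OCc3ccccc3)c(OC)c2)C1(C(=O)O)C(=O)O | intermediate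
8 | (1R,5S,6R)-6-(4-benzyloxy-3-methoxyphenyl)-2-oxo-3-oxabicyclo[3.1.0]hexane-1-carboxylic acid | OC(=O)[C@]12C(=O)OC[C@H]1[C@@H]2c1ccc(OCc2ccccc2)c(OC)c1 | intermediate
9 | (1R,5S,6R)-6-(4-benzyloxy-3-methoxyphenyl)-1-(hydroxymethyl)-3-oxabicyclo[3.1.0]hexan-2-one | OC[C@]12C(=O)OC[C@H]1[C@@H]2c1ccc(OCc2ccccc2)c(OC)c1 | intermediate
10 | ring-opened zwitterion: lactone enolate at C8' (scandium-bound in the flask) with benzylic cation at C7 (not isolated) | OCC1=C([O-])OC[C@H]1[CH+]c1ccc(OCc2ccccc2)c(OC)c1 | intermediate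
11 | (1S,5S,6R)-6-(4-benzyloxy-3-methoxyphenyl)-3,7-dioxabicyclo[3.3.0]octan-2-one (cis-fused, aryl exo) | COc1cc([C@@H]2OC[C@@H]3[C@H]2COC3=O)ccc1OCc1ccccc1 | intermediate
12 | 4-bromo-2,6-dimethoxyphenol | COc1cc(Br)cc(OC)c1O | starting material
13 | bromoacetic acid | OC(=O)CBr | starting material
14 | 2-(4-bromo-2,6-dimethoxyphenoxy)acetic acid | COc1cc(Br)cc(OC)c1OCC(=O)O | intermediate
15 | (S)-4-benzyloxazolidin-2-one | O=C1N[C@@H](Cc2ccccc2)CO1 | starting material
16 | 2-(4-bromo-2,6-dimethoxyphenoxy)acetic pivalic anhydride (not isolated) | COc1cc(Br)cc(OC)c1OCC(=O)OC(=O)C(C)(C)C | intermediate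
17 | (S)-4-benzyl-3-[2-(4-bromo-2,6-dimethoxyphenoxy)acetyl]oxazolidin-2-one | COc1cc(Br)cc(OC)c1OCC(=O)N1[C@@H](Cc2ccccc2)COC1=O | intermediate
18 | 4-benzyloxy-3,5-dimethoxybenzaldehyde | COc1cc(C=O)cc(OC)c1OCc1ccccc1 | starting material
19 | Z-dibutylboron enolate of 17 (not isolated) | CCCCB(CCCC)O/C(=C\Oc1c(OC)cc(Br)cc1OC)N1[C@@H](Cc2ccccc2)COC1=O | intermediate
20 | (S)-4-benzyl-3-[(2S,3R)-3-(4-benzyloxy-3,5-dimethoxyphenyl)-2-(4-bromo-2,6-dimethoxyphenoxy)-3-hydroxypropanoyl]oxazolidin-2-one | COc1cc(Br)cc(OC)c1O[C@H](C(=O)N1[C@@H](Cc2ccccc2)COC1=O)[C@H](O)c1cc(OC)c(OCc2ccccc2)c(OC)c1 | intermediate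
21 | (1R,2R)-1-(4-benzyloxy-3,5-dimethoxyphenyl)-2-(4-bromo-2,6-dimethoxyphenoxy)propane-1,3-diol | COc1cc(Br)cc(OC)c1O[C@H](CO)[C@H](O)c1cc(OC)c(OCc2ccccc2)c(OC)c1 | intermediate
22 | (1R,2R)-1-(4-benzyloxy-3,5-dimethoxyphenyl)-2-(4-bromo-2,6-dimethoxyphenoxy)-1,3-bis(tert-butyldimethylsilyloxy)propane | COc1cc(Br)cc(OC)c1O[C@H](CO[Si](C)(C)C(C)(C)C)[C@H](O[Si](C)(C)C(C)(C)C)c1cc(OC)c(OCc2ccccc2)c(OC)c1 | intermediate
23 | aryllithium from 22 (lithium in place of bromine; not isolated) | [Li]c1cc(OC)c(O[C@H](CO[Si](C)(C)C(C)(C)C)[C@H](O[Si](C)(C)C(C)(C)C)c2cc(OC)c(OCc3ccccc3)c(OC)c2)c(OC)c1 | intermediate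
24 | (1S,5S,6R)-2-ArD-6-(4-benzyloxy-3-methoxyphenyl)-3,7-dioxabicyclo[3.3.0]octan-2-ol (C7' lactol, anomeric mixture) | COc1cc([C@@H]2OC[C@@H]3[C@H]2COC3(O)c2cc(OC)c(O[C@H](CO[Si](C)(C)C(C)(C)C)[C@H](O[Si](C)(C)C(C)(C)C)c3cc(OC)c(OCc4ccccc4)c(OC)c3)c(OC)c2)ccc1OCc1ccccc1 | intermediate
25 | bicyclic C7' oxocarbenium hydroxytrifluoroborate (not isolated) | COc1cc([C@@H]2OC[C@@H]3[C@H]2C[O+]=C3c2cc(OC)c(O[C@H](CO[Si](C)(C)C(C)(C)C)[C@H](O[Si](C)(C)C(C)(C)C)c3cc(OC)c(OCc4ccccc4)c(OC)c3)c(OC)c2)ccc1OCc1ccccc1.O[B-](F)(F)F | intermediate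
26 | (1S,2S,5S,6R)-2-ArD-6-(4-benzyloxy-3-methoxyphenyl)-3,7-dioxabicyclo[3.3.0]octane (fully protected target) | COc1cc([C@@H]2OC[C@@H]3[C@H]2CO[C@@H]3c2cc(OC)c(O[C@H](CO[Si](C)(C)C(C)(C)C)[C@H](O[Si](C)(C)C(C)(C)C)c3cc(OC)c(OCc4ccccc4)c(OC)c3)c(OC)c2)ccc1OCc1ccccc1 | intermediate
27 | 4,4''-di-O-benzyl ether of the target | COc1cc([C@@H]2OC[C@@H]3[C@H]2CO[C@@H]3c2cc(OC)c(O[C@H](CO)[C@H](O)c3cc(OC)c(OCc4ccccc4)c(OC)c3)c(OC)c2)ccc1OCc1ccccc1 | intermediate
28 | CNP0317965.1 (7R,8S,7'S,8'S,7''R,8''R) | COc1cc([C@@H]2OC[C@@H]3[C@H]2CO[C@@H]3c2cc(OC)c(O[C@H](CO)[C@H](O)c3cc(OC)c(O)c(OC)c3)c(OC)c2)ccc1O | target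

**Step count**
Total: 15 steps. Longest linear sequence: 10 steps (steps 1–6 and 12–15, from 1); the aryl bromide branch (steps 7–11) joins at step 12.

**Steps most likely to fail**

Step 6 (proposed new method). The singly activated cyclopropane may fail to ionise under the mild Lewis acid. The benzylic cation may also lose the proton on C8 or be captured by another arene faster than the C9' hydroxyl closes ring B, and reversible elimination would erode the enantiomeric purity relayed from C8. The fallback uses known chemistry and sets out from 9. Oxidation with Dess–Martin periodinane (NaHCO3, CH2Cl2) should give (1R,5S,6R)-6-(4-benzyloxy-3-methoxyphenyl)-2-oxo-3-oxabicyclo[3.1.0]hexane-1-carbaldehyde F1, a doubly activated donor–acceptor cyclopropane. Its Cloke–Wilson rearrangement (Sc(OTf)3 5 mol %, CH2Cl2, rt, if it does not occur on its own) should form the O1–C7 bond through the formyl oxygen and give (3aS,4R)-4-(4-benzyloxy-3-methoxyphenyl)-3a,4-dihydro-1H,3H-furo[3,4-c]furan-1-one F2. Hydrogenation of the C8'=C9' enol ether from the convex face (H2, Rh/Al2O3, EtOAc, which spares the benzyl ether) should then give the cis-fused lactone. The fallback comes back to the route at 11.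

Step 13. Hydride delivery may lose facial selectivity, BF3 may epimerise C7' to the exo aryl isomer, or the benzylic C–O bonds at C7 and C7'' may ionise and be reduced. The fallback sets out from 24 and avoids Lewis acid. Reagent-controlled Corey–Bakshi–Shibata reduction of the open hydroxy ketone tautomer ((R)-2-methyl-CBS-oxazaborolidine, BH3·SMe2, THF) should give the (7'S)-diol F3. Selective sulfonylation of the primary C9 hydroxyl (MsCl, pyridine, CH2Cl2, 0 °C) should give the primary mesylate F4, which on warming is displaced by the C7' hydroxyl. This closes ring C at C9 with retention at C7' and comes back to the route at 26.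

Step 12. The basic aryllithium may enolise the lactone at C8' instead of adding, or a second equivalent may add after ring opening. The fallback sets out from 11. Aminolysis with Me(MeO)NH·HCl and iPrMgCl (THF, −20 °C) should give the hydroxy Weinreb amide F5. Its hydroxyl is deprotonated with one equivalent of iPrMgCl before aryllithium 23 is added; the chelated adduct cannot add twice and is released on aqueous work-up as the hydroxy ketone. This closes to the lactol (the cis isomer is the sink, C8' being epimerisable) and comes back to the route at 24.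

**Further compounds**
F1 | step 6 | (1R,5S,6R)-6-(4-benzyloxy-3-methoxyphenyl)-2-oxo-3-oxabicyclo[3.1.0]hexane-1-carbaldehyde | O=C[C@]12C(=O)OC[C@H]1[C@@H]2c1ccc(OCc2ccccc2)c(OC)c1
F2 | step 6 | (3aS,4R)-4-(4-benzyloxy-3-methoxyphenyl)-3a,4-dihydro-1H,3H-furo[3,4-c]furan-1-one | COc1cc([C@@H]2OC=C3[C@H]2COC3=O)ccc1OCc1ccccc1
F3 | step 13 | (7'S)-diol: 2-aryl tetrahydrofuran (ring B) carrying CH2OH on C8 and (S)-CH(OH)ArD on C8' | COc1cc([C@@H]2OC[C@H]([C@H]2CO)[C@H](O)c2cc(OC)c(O[C@H](CO[Si](C)(C)C(C)(C)C)[C@H](O[Si](C)(C)C(C)(C)C)c3cc(OC)c(OCc4ccccc4)c(OC)c3)c(OC)c2)ccc1OCc1ccccc1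
F4 | step 13 | primary C9 methanesulfonate of F3 | COc1cc([C@@H]2OC[C@H]([C@H]2COS(C)(=O)=O)[C@H](O)c2cc(OC)c(O[C@H](CO[Si](C)(C)C(C)(C)C)[C@H](O[Si](C)(C)C(C)(C)C)c3cc(OC)c(OCc4ccccc4)c(OC)c3)c(OC)c2)ccc1OCc1ccccc1
F5 | step 12 | (3S,4S,5R)-5-(4-benzyloxy-3-methoxyphenyl)-4-(hydroxymethyl)-N-methoxy-N-methyltetrahydrofuran-3-carboxamide | COc1cc([C@@H]2OC[C@@H](C(=O)N(C)OC)[C@H]2CO)ccc1OCc1ccccc1
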